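Eight days at 5 °C should leave theta a small remainder of starting material, and that remainder is what I compute.

the same everywhere: starting material 0.15 M

| run | partner | free catalyst | temperature | remark | time |
|---|---|---|---|---|---|
| summer | 0.15 M | 0.30 mM | −10 °C | run made earlier |  |
| noon | 0.15 M | 0.20 mM | 5 °C | run made earlier |  |
| autumn | 0.15 M | 0.45 mM | −10 °C | run made earlier |  |
| eta | 0.150 M (fed, over 5.0 d) | 0.30 mM | 5 °C | all else is in the flask from the start; the feed brings no volume worth counting | 8.0 d |
| theta | 0.150 M | 0.30 mM | 5 °C | everything together at the start | 8.0 d |
| zeta | 0.150 M | 0.30 mM |  | everything together at the start at −25 °C, warmed to 5 °C at 5.0 d | 8.0 d |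
| delta | 0.150 M (fed, over 5.0 d) | 0.30 mM |  | the addition at −25 °C, then warmed to 5 °C; the feed brings no volume worth counting | 8.0 d |

| run | time / d | product / % | starting material / % |
|---|---|---|---|
| summer | 1.25 | 37.5 | 61.8 |
| summer | 4.00 | 75.8 | 23.9 |
| summer | 6.00 | 85.8 | 14.1 |
| summer | 10.0 | 92.9 | 7.7 |
| noon | 0.833 | 48.8 | 51.9 |
| noon | 1.67 | 69.3 | 29.1 |
| noon | 4.00 | 87.5 | 12.3 |
| noon | 10.0 | 95.5 | 4.8 |
| autumn | 5.00 | 88.9 | 10.2 |
| autumn | 10.0 | 95.1 | 4.5 |
| autumn | 15.0 | 97.7 | 2.6 |
| autumn | 20.0 | 97.6 | 1.2 |

(readings scatter by 0.5 percentage points)

- the numbers in the tables scatter by 0.5 percentage points (one standard deviation)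
- steps thought possible: partner + catalyst intermediate A -> catalyst intermediate B; catalyst intermediate B -> free catalyst + product; starting material + free catalyst <-> catalyst intermediate A

- the flask with the highest amount of product, in percent of the starting material charged ("all alike" if they lie within 1.5 percentage points) (eta / theta / zeta / delta / all alike)
- final product, as a percentage of the starting material charged, in eta
- final product, as a percentage of the starting material charged, in theta
- final product, as a percentage of the starting material charged, in zeta
- final product, as a percentage of the starting material charged, in delta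

**Why the remainder?** In eta, theta, zeta and delta free catalyst is 0.200% of the starting material, so the catalyst forms hold little of it and product is the complement of the remainder f, which is c(starting material) over its charge.

**How does f fall late in a run?** Starting material and partner are charged equal and are used one for one, so c(starting material) and c(partner) should fall together, as in a second-order tail. The reciprocal of f should then climb in a straight line. The last two noon readings show a climb of 10.6 /mM/d. This reading is the tail constant, the rise in the reciprocal of f per mM of free catalyst charged and per day.

**One run. Does dividing by catalyst hold?** At −10 °C the summer run gives 4.91 /mM/d, and the autumn run gives 5.52 /mM/d. Their loadings differ by a factor 1.50, their constants by 1.12, so I divide by catalyst. The summer value is about half the noon one.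

**Theta, then?** Theta has the noon temperature with 0.30 mM of free catalyst. From the noon reading at 4.00 d, where the reciprocal stands at 8.13, theta's extra catalyst-time adds 16.9. That gives f = 3.99% and product 96.0%.

**Can another flask beat theta?** Eta has theta's temperature, but its partner arrives over 5.0 d. Zeta and delta spend 5.0 d at −25 °C, colder than any run so far. I put theta first.

The forecast also names theta, with eta 93%, theta 96.1% (95.5% to 96.8%), zeta 90.9% and delta 90.2%. Its ground for theta is this: “Theta equals noon at 12 d: about 96%.” My figure rests on the same noon run, so the two count as one estimate.

**Result.** The highest product stands in theta, at 96.3%, with eta 93.3%, zeta 90.1% and delta 89.9%.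

    partner + catalyst intermediate A → catalyst intermediate B (k = 1360 /M/h, Ea = 37.0 kJ/mol)
    catalyst intermediate B → free catalyst + product (k = 149 /h, Ea = 84.0 kJ/mol)
    starting material + free catalyst ⇌ catalyst intermediate A (K = 2.69 /M, k = 544 /M/h, Ea = 54.0 kJ/mol, ΔH = −15.0 kJ/mol)
    (constants at 5 °C)

Theta ends with 3.65% of its starting material left, against my 3.99%, and free catalyst, the resting state, stands at 98.5% of the catalyst charged. Eta is the next case. At 5.00 d, when its feed stops, starting material and partner stand equal at 20.6% and 20.6%, each of its own charge. The tail constant over the remaining 3.00 d at 0.30 mM adds 9.53 to the reciprocal, which gives f = 6.96%. Eta's remainder at 8.00 d is 6.65%.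

(The numbers in the tables were generated by integration on assumed constants; noise was put on by code.)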